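**Strategy.** Ring C (the pyran) is disconnected at the aryl ether bond O1–C8a, which turns the flavan into an open (S)-1,3-diarylpropan-1-ol with chlorine on C8a of ring A. The key step, a palladium-catalysed intramolecular etherification, closes ring C without touching any bond at C2, so the carbinol centre set by asymmetric transfer hydrogenation becomes the (2S) centre with retention; closure at O1–C2 would ionise the 2-methoxybenzylic carbon instead. It exploits that C8a is ortho to the C4a tether and para to C6: one salicylaldehyde supplies CHO (the diarylmethine carbon, via chalcone and rhodium-catalysed arylation), C–Br (C4a chain, Heck) and C–Cl (C8a).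

Key step: step 10

Remark: 5-bromo-4-chloro-2-hydroxybenzaldehyde (1) is taken as a catalogue compound, and the (S,S) antipode of the diene ligand in step 4 is assigned by analogy with simpler acyclic enones; the mirror-image ligand would be used if a trial run shows the opposite sense.

**Step 1**
Reactants: 1 5-bromo-4-chloro-2-hydroxybenzaldehyde
Product: 2 2-(benzyloxy)-5-bromo-4-chlorobenzaldehyde
Conditions: BnBr, K2CO3, DMF, rt
Reagents that add atoms: benzyl bromide BrCc1ccccc1
Why: Williamson etherification of the phenoxide, the only nucleophilic site, protects the future C7 hydroxyl for the organometallic steps.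

**Step 2**
Reactants: 3 1-[4-(benzyloxy)-2-hydroxyphenyl]ethan-1-one
Product: 4 1-[4-(benzyloxy)-2-methoxyphenyl]ethan-1-one
Conditions: MeI, K2CO3, acetone, reflux
Reagents that add atoms: iodomethane CI
Why: Williamson O-methylation of the chelated ortho-hydroxy ketone under carbonate conditions installs the methyl ether that stays in the target.

**Step 3**
Reactants: 2 2-(benzyloxy)-5-bromo-4-chlorobenzaldehyde; 4 1-[4-(benzyloxy)-2-methoxyphenyl]ethan-1-one
Product: 6 (E)-3-[2-(benzyloxy)-5-bromo-4-chlorophenyl]-1-[4-(benzyloxy)-2-methoxyphenyl]prop-2-en-1-one, via aldol adduct 5 (not isolated)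
Conditions: KOH (aq), EtOH/THF, rt
Reagents that add atoms: none
Why: Claisen–Schmidt condensation, in which the methyl ketone enolate adds to the non-enolisable aldehyde and the aldol adduct dehydrates to the more stable E-enone.

**Step 4**
Reactants: 6 the chalcone from step 3; 7 [4-(benzyloxy)phenyl]boronic acid
Product: 8 (3R)-3-[2-(benzyloxy)-5-bromo-4-chlorophenyl]-3-[4-(benzyloxy)phenyl]-1-[4-(benzyloxy)-2-methoxyphenyl]propan-1-one
Conditions: [RhCl(C2H4)2]2 (2.5 mol%), (S,S)-2,5-diphenylbicyclo[2.2.2]octa-2,5-diene (5.5 mol%), KOH (0.5 equiv, aq), 1,4-dioxane, 50 °C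
Reagents that add atoms: none
Why: Hayashi–Miyaura asymmetric 1,4-addition, in which the chiral diene on monovalent rhodium should direct the aryl group to the Si face of C-β and so set the (R) diarylmethine centre, with aryl bromide and chloride inert under these conditions.

**Step 5**
Reactants: 8 the (3R)-β,β-diaryl ketone
Product: 10 (R)-1-(benzyloxy)-4-bromo-5-chloro-2-{1-[4-(benzyloxy)phenyl]-3-[4-(benzyloxy)-2-methoxyphenyl]propyl}benzene, via benzylic alcohol 9 (not isolated)
Conditions: Et3SiH (4 equiv), TFA, CH2Cl2, 0 °C to rt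
Reagents that add atoms: none
Why: Ionic hydrogenation: the 2,4-dialkoxyaryl ketone is reduced to the benzylic alcohol, which ionises to a strongly stabilised cation and takes a second hydride, while the diarylmethine centre, halides and benzyl ethers are not involved.

**Step 6**
Reactants: 11 5-hydroxy-2-methoxybenzaldehyde
Product: 12 5-(benzyloxy)-2-methoxybenzaldehyde
Conditions: BnBr, K2CO3, DMF, rt
Reagents that add atoms: benzyl bromide BrCc1ccccc1
Why: Williamson etherification of the only phenol.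

**Step 7**
Reactants: 12 5-(benzyloxy)-2-methoxybenzaldehyde
Product: 13 rac-1-[5-(benzyloxy)-2-methoxyphenyl]prop-2-en-1-ol
Conditions: vinylmagnesium bromide, THF, 0 °C; aq NH4Cl
Reagents that add atoms: vinylmagnesium bromide C=C[Mg]Br
Why: Grignard 1,2-addition to the aldehyde; the carbinol may be racemic because step 8 converts it into a ketone.

**Step 8**
Reactants: 10 the aryl bromide from step 5; 13 rac-1-[5-(benzyloxy)-2-methoxyphenyl]prop-2-en-1-ol
Product: 15 3-{4-(benzyloxy)-2-chloro-5-[(1R)-1-[4-(benzyloxy)phenyl]-3-[4-(benzyloxy)-2-methoxyphenyl]propyl]phenyl}-1-[5-(benzyloxy)-2-methoxyphenyl]propan-1-one, via enol 14 (not isolated)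
Conditions: Pd(OAc)2 (5 mol%), Bu4NCl, NaHCO3, DMF, 90 °C
Reagents that add atoms: none
Why: Mizoroki–Heck arylation of an allylic alcohol with redox isomerisation: aryl–palladium adds to the terminal alkene carbon, β-hydride elimination towards the carbinol gives the enol and then the saturated ketone, and zerovalent palladium without a strong donor ligand inserts into C–Br but not C–Cl.

**Step 9**
Reactants: 15 the aryl ketone from step 8
Product: 16 (1S)-3-{4-(benzyloxy)-2-chloro-5-[(1R)-1-[4-(benzyloxy)phenyl]-3-[4-(benzyloxy)-2-methoxyphenyl]propyl]phenyl}-1-[5-(benzyloxy)-2-methoxyphenyl]propan-1-ol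
Conditions: RuCl(p-cymene)[(S,S)-TsDPEN] (1 mol%), HCO2H/Et3N (5:2), CH2Cl2, 35 °C
Reagents that add atoms: none
Why: Noyori–Ikariya asymmetric transfer hydrogenation, in which the (S,S)-TsDPEN ruthenium hydride should deliver hydride to the Re face of the aryl alkyl ketone and give the (S) carbinol by catalyst control, independent of the remote (R) centre.

**Step 10**
Reactants: 16 the (1S)-chloro alcohol
Product: 17 (2S)-7-(benzyloxy)-2-[5-(benzyloxy)-2-methoxyphenyl]-6-[(1R)-1-[4-(benzyloxy)phenyl]-3-[4-(benzyloxy)-2-methoxyphenyl]propyl]-3,4-dihydro-2H-chromene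
Conditions: Pd(OAc)2 (5 mol%), rac-2-(di-tert-butylphosphino)-1,1'-binaphthyl (6 mol%), Cs2CO3, toluene, 80 °C
Reagents that add atoms: none
Why: Zerovalent palladium, formed in situ from Pd(OAc)2 and the bulky electron-rich biaryl di-tert-butylphosphine, inserts into the C8a–Cl bond, Cs2CO3 deprotonates the coordinated carbinol, and C(sp2)–O reductive elimination from the aryl(alkoxo)palladium species forms O1–C8a. The closest known reaction type is the Buchwald–Hartwig-type intramolecular etherification of aryl halides with secondary alcohols under weak-base conditions. The six-membered pyran ring (O1, C2, C3, C4, C4a, C8a) is closed in exo fashion onto the arene carbon by reductive elimination from a seven-membered oxapalladacycle. No stereocentre is created: the C2 configuration from step 9 is retained because no bond to C2 is broken, and the remote diarylmethine centre is untouched. The step needs C–O reductive elimination to outrun β-hydride elimination from the secondary alkoxide, which the hindered monophosphine and the intramolecular setting should secure, and the single C–Cl bond ortho to the tether fixes the site of closure.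

**Step 11**
Reactants: 17 the tetra-O-benzyl flavan
Product: 18 (2S)-6-[(1R)-3-(4-hydroxy-2-methoxyphenyl)-1-(4-hydroxyphenyl)propyl]-2-(5-hydroxy-2-methoxyphenyl)-3,4-dihydro-2H-chromen-7-ol (CNP0239474.1)
Conditions: H2 (1 atm), Pd/C (10 wt%), EtOAc/MeOH, rt
Reagents that add atoms: none
Why: Hydrogenolysis of the four aryl benzyl ethers; the cyclic benzylic C2–O1 ether and the methyl ethers should cleave far more slowly under neutral conditions at 1 atm.

**Compound list**
1 | 5-bromo-4-chloro-2-hydroxybenzaldehyde | O=Cc1cc(Br)c(Cl)cc1O | starting material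
2 | 2-(benzyloxy)-5-bromo-4-chlorobenzaldehyde | O=Cc1cc(Br)c(Cl)cc1OCc1ccccc1 | intermediate
3 | 1-[4-(benzyloxy)-2-hydroxyphenyl]ethan-1-one | CC(=O)c1ccc(OCc2ccccc2)cc1O | starting material
4 | 1-[4-(benzyloxy)-2-methoxyphenyl]ethan-1-one | COc1cc(OCc2ccccc2)ccc1C(C)=O | intermediate
5 | rac-3-[2-(benzyloxy)-5-bromo-4-chlorophenyl]-1-[4-(benzyloxy)-2-methoxyphenyl]-3-hydroxypropan-1-one (aldol adduct) | COc1cc(OCc2ccccc2)ccc1C(=O)CC(O)c1cc(Br)c(Cl)cc1OCc1ccccc1 | intermediate (not isolated)
6 | (E)-3-[2-(benzyloxy)-5-bromo-4-chlorophenyl]-1-[4-(benzyloxy)-2-methoxyphenyl]prop-2-en-1-one | COc1cc(OCc2ccccc2)ccc1C(=O)/C=C/c1cc(Br)c(Cl)cc1OCc1ccccc1 | intermediate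
7 | [4-(benzyloxy)phenyl]boronic acid | OB(O)c1ccc(OCc2ccccc2)cc1 | starting material
8 | (3R)-3-[2-(benzyloxy)-5-bromo-4-chlorophenyl]-3-[4-(benzyloxy)phenyl]-1-[4-(benzyloxy)-2-methoxyphenyl]propan-1-one | COc1cc(OCc2ccccc2)ccc1C(=O)C[C@H](c1ccc(OCc2ccccc2)cc1)c1cc(Br)c(Cl)cc1OCc1ccccc1 | intermediate
9 | (3R)-3-[2-(benzyloxy)-5-bromo-4-chlorophenyl]-3-[4-(benzyloxy)phenyl]-1-[4-(benzyloxy)-2-methoxyphenyl]propan-1-ol, both C1 epimers (benzylic alcohol) | COc1cc(OCc2ccccc2)ccc1C(O)C[C@H](c1ccc(OCc2ccccc2)cc1)c1cc(Br)c(Cl)cc1OCc1ccccc1 | intermediate (not isolated)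
10 | (R)-1-(benzyloxy)-4-bromo-5-chloro-2-{1-[4-(benzyloxy)phenyl]-3-[4-(benzyloxy)-2-methoxyphenyl]propyl}benzene | COc1cc(OCc2ccccc2)ccc1CC[C@H](c1ccc(OCc2ccccc2)cc1)c1cc(Br)c(Cl)cc1OCc1ccccc1 | intermediate
11 | 5-hydroxy-2-methoxybenzaldehyde | COc1ccc(O)cc1C=O | starting material
12 | 5-(benzyloxy)-2-methoxybenzaldehyde | COc1ccc(OCc2ccccc2)cc1C=O | intermediate
13 | rac-1-[5-(benzyloxy)-2-methoxyphenyl]prop-2-en-1-ol | COc1ccc(OCc2ccccc2)cc1C(O)C=C | intermediate
14 | enol of ketone 15, 3-aryl-1-[5-(benzyloxy)-2-methoxyphenyl]prop-1-en-1-ol with the (1R)-diarylmethine side chain | COc1cc(OCc2ccccc2)ccc1CC[C@H](c1ccc(OCc2ccccc2)cc1)c1cc(CC=C(O)c2cc(OCc3ccccc3)ccc2OC)c(Cl)cc1OCc1ccccc1 | intermediate (not isolated)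
15 | 3-{4-(benzyloxy)-2-chloro-5-[(1R)-1-[4-(benzyloxy)phenyl]-3-[4-(benzyloxy)-2-methoxyphenyl]propyl]phenyl}-1-[5-(benzyloxy)-2-methoxyphenyl]propan-1-one | COc1cc(OCc2ccccc2)ccc1CC[C@H](c1ccc(OCc2ccccc2)cc1)c1cc(CCC(=O)c2cc(OCc3ccccc3)ccc2OC)c(Cl)cc1OCc1ccccc1 | intermediate
16 | (1S)-3-{4-(benzyloxy)-2-chloro-5-[(1R)-1-[4-(benzyloxy)phenyl]-3-[4-(benzyloxy)-2-methoxyphenyl]propyl]phenyl}-1-[5-(benzyloxy)-2-methoxyphenyl]propan-1-ol | COc1cc(OCc2ccccc2)ccc1CC[C@H](c1ccc(OCc2ccccc2)cc1)c1cc(CC[C@H](O)c2cc(OCc3ccccc3)ccc2OC)c(Cl)cc1OCc1ccccc1 | intermediate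
17 | (2S)-7-(benzyloxy)-2-[5-(benzyloxy)-2-methoxyphenyl]-6-[(1R)-1-[4-(benzyloxy)phenyl]-3-[4-(benzyloxy)-2-methoxyphenyl]propyl]-3,4-dihydro-2H-chromene | COc1cc(OCc2ccccc2)ccc1CC[C@H](c1ccc(OCc2ccccc2)cc1)c1cc2c(cc1OCc1ccccc1)O[C@H](c1cc(OCc3ccccc3)ccc1OC)CC2 | intermediate
18 | (2S)-6-[(1R)-3-(4-hydroxy-2-methoxyphenyl)-1-(4-hydroxyphenyl)propyl]-2-(5-hydroxy-2-methoxyphenyl)-3,4-dihydro-2H-chromen-7-ol | COc1cc(O)ccc1CC[C@H](c1ccc(O)cc1)c1cc2c(cc1O)O[C@H](c1cc(O)ccc1OC)CC2 | target

**Step count.** Total: 11 steps. Longest linear sequence: 8 steps (1, 3, 4, 5, 8, 9, 10, 11).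

**Steps most likely to fail**

Step 10 (key step). β-Hydride elimination from the secondary palladium alkoxide may outpace C–O reductive elimination and return ketone 15 together with dechlorinated arene, and oxidative addition into the electron-rich C–Cl bond may be slow. The fallback sets out from ketone 15. Palladium-catalysed intramolecular O-arylation of its enolate (Pd2(dba)3, tBuXPhos, NaOtBu, toluene, 100 °C) still forms O1–C8a, but through an oxygen nucleophile that has no hydrogen on the oxygen-bearing carbon, and should give the 2-aryl-4H-chromene F1. Iridium-catalysed asymmetric hydrogenation of the enol ether double bond ([Ir(cod)(L)]BArF, L = a chiral phosphinooxazoline whose antipode is chosen for the 2S product, H2 50 bar, CH2Cl2) then sets C2 and rejoins the route at 17.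

Step 4. Carbometalation of the hindered ortho-benzyloxy chalcone may be slow, so that protodeboronation of 7 takes over, or the facial discrimination on the acyclic enone may be insufficient. The fallback sets out from 1. Wittig olefination with lactonisation (Ph3P=CHCO2Et, N,N-diethylaniline, reflux) should give 6-bromo-7-chlorocoumarin F2. Hayashi–Miyaura addition of 7 to this conformationally locked cyclic enoate (Rh(acac)(C2H4)2, (R)-Segphos, dioxane/H2O, 60 °C) should give (4R)-4-[4-(benzyloxy)phenyl]-6-bromo-7-chlorochroman-2-one F3. Lactone opening with MeNH(OMe)·HCl and AlMe3 (CH2Cl2, 0 °C to rt) leads to the phenolic Weinreb amide F4, and O-benzylation (BnBr, K2CO3, DMF) to the benzyl ether F5. Addition of [4-(benzyloxy)-2-methoxyphenyl]magnesium bromide F6 (from 4-(benzyloxy)-1-bromo-2-methoxybenzene and Mg, THF, 0 °C) returns to ketone 8.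

Step 5. Under the acidic conditions benzyl ethers may be lost, and the benzylic cation may cyclise onto a neighbouring arene to an indane instead of taking hydride. The fallback sets out from 8. Condensation with TsNHNH2 (EtOH, cat. AcOH, reflux) should give the tosylhydrazone F7. Reduction with catecholborane (CHCl3, 0 °C) and decomposition of the adduct with NaOAc·3H2O (reflux) proceeds through a diazene with loss of nitrogen, not through a carbocation, and rejoins the route at 10.

**Further compounds**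
F1 | step 10 | 7-(benzyloxy)-2-[5-(benzyloxy)-2-methoxyphenyl]-6-[(1R)-1-[4-(benzyloxy)phenyl]-3-[4-(benzyloxy)-2-methoxyphenyl]propyl]-4H-chromene | COc1cc(OCc2ccccc2)ccc1CC[C@H](c1ccc(OCc2ccccc2)cc1)c1cc2c(cc1OCc1ccccc1)OC(c1cc(OCc3ccccc3)ccc1OC)=CC2
F2 | step 4 | 6-bromo-7-chloro-2H-chromen-2-one | O=C1C=Cc2cc(Br)c(Cl)cc2O1
F3 | step 4 | (4R)-4-[4-(benzyloxy)phenyl]-6-bromo-7-chlorochroman-2-one | O=C1C[C@H](c2ccc(OCc3ccccc3)cc2)c2cc(Br)c(Cl)cc2O1
F4 | step 4 | (3R)-3-[4-(benzyloxy)phenyl]-3-(5-bromo-4-chloro-2-hydroxyphenyl)-N-methoxy-N-methylpropanamide | CON(C)C(=O)C[C@H](c1ccc(OCc2ccccc2)cc1)c1cc(Br)c(Cl)cc1O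
F5 | step 4 | (3R)-3-[2-(benzyloxy)-5-bromo-4-chlorophenyl]-3-[4-(benzyloxy)phenyl]-N-methoxy-N-methylpropanamide | CON(C)C(=O)C[C@H](c1ccc(OCc2ccccc2)cc1)c1cc(Br)c(Cl)cc1OCc1ccccc1
F6 | step 4 | [4-(benzyloxy)-2-methoxyphenyl]magnesium bromide | COc1cc(OCc2ccccc2)ccc1[Mg]Br
F7 | step 5 | 4-methylbenzenesulfonohydrazone of ketone 8 (3R) | COc1cc(OCc2ccccc2)ccc1C(=NNS(=O)(=O)c1ccc(C)cc1)C[C@H](c1ccc(OCc2ccccc2)cc1)c1cc(Br)c(Cl)cc1OCc1ccccc1
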